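## Retrosynthetic overview

1. Target 18 ⇐ tri-O-benzyl biflavone 17 by hydrogenolysis (methyl ethers permanent, benzyl ethers temporary).
2. Pyranone ring C of flavone unit B (the 5-hydroxy-7-methoxy half) ⇐ oxidative cyclisation of 2'-hydroxychalcone 15 ⇐ Claisen–Schmidt aldol condensation of flavonyl-benzaldehyde 11 with acetophenone 13; this is the key C–C bond that joins the two halves.
3. Biaryl bond of 11 ⇐ Suzuki coupling of 6-iodoflavone 9 with boronic acid 10; the C6 iodide ⇐ 5-OH-directed iodination of 7-O-benzylacacetin 7.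
4. Pyranone ring C of flavone unit A (acacetin 6) ⇐ crossed Claisen condensation of phloroacetophenone 1 with 4-methoxybenzoyl chloride 2, then cyclodehydration.
5. Ring order: pyranone of unit A first, biaryl bond second, pyranone of unit B last.

Assumption: the SMILES has no stereocentre and no assigned axial configuration, so the target is made as drawn, without control of the tri-ortho-substituted biaryl axis.

## Route

Step 1
Reactants: 1 2',4',6'-trihydroxyacetophenone (dried, anhydrous); 2 4-methoxybenzoyl chloride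
Product: 4 1-(4-methoxyphenyl)-3-(2,4,6-trihydroxyphenyl)propane-1,3-dione, via tetralithium enolate 3 (not isolated)
Conditions: LiN(SiMe3)2 (5 equiv), THF, −78 → −10 °C; then 2 (1.0 equiv), −78 °C → rt; aq. HCl work-up
Reagents that add atoms: none
Why: Crossed Claisen condensation: LiN(SiMe3)2 turns 1 into its tris-phenoxide ketone enolate, whose carbon terminus is acylated by the non-enolisable acid chloride 2, and the fifth equivalent of base deprotonates the 1,3-diketone formed so that the condensation runs to completion without O-protection.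

Step 2
Reactants: 4 1-(4-methoxyphenyl)-3-(2,4,6-trihydroxyphenyl)propane-1,3-dione
Product: 6 acacetin [5,7-dihydroxy-2-(4-methoxyphenyl)-4H-chromen-4-one], via 2-hydroxyflavanone hemiketal 5 (not isolated)
Conditions: AcOH, H2SO4 (0.5 vol %), 95–100 °C, 1 h
Reagents that add atoms: none
Why: Acid-catalysed cyclodehydration (hemiketal formation, then loss of water) closes ring C, and because ring A of 4 is symmetric either ortho-hydroxyl gives the same flavone.

Step 3
Reactants: 6 acacetin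
Product: 7 7-(benzyloxy)-5-hydroxy-2-(4-methoxyphenyl)-4H-chromen-4-one
Conditions: BnBr (1.05 equiv), K2CO3 (1.2 equiv), DMF, rt
Reagents that add atoms: benzyl bromide, BrCc1ccccc1
Why: Williamson etherification: the 7-OH is the most acidic and is not hydrogen-bonded, whereas the 5-OH is locked in a chelate with the C4 carbonyl and stays free under these mild conditions.

Step 4
Reactants: 7 7-(benzyloxy)-5-hydroxy-2-(4-methoxyphenyl)-4H-chromen-4-one
Product: 8 7-(benzyloxy)-5-hydroxy-6-iodo-2-(4-methoxyphenyl)-4H-chromen-4-one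
Conditions: BnMe3N·ICl2 (1.1 equiv), CaCO3 (2 equiv), CH2Cl2/MeOH (5:2), rt
Reagents that add atoms: benzyltrimethylammonium dichloroiodate, C[N+](C)(C)Cc1ccccc1.Cl[I-]Cl
Why: Electrophilic aromatic iodination: in 5-hydroxy-7-alkoxyflavones the free, chelated 5-OH steers the iodinating agent to its ortho carbon C6 rather than to C8, and CaCO3 buffers the HCl so that the benzyl ether survives.

Step 5
Reactants: 8 7-(benzyloxy)-5-hydroxy-6-iodo-2-(4-methoxyphenyl)-4H-chromen-4-one
Product: 9 5,7-bis(benzyloxy)-6-iodo-2-(4-methoxyphenyl)-4H-chromen-4-one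
Conditions: BnBr (1.5 equiv), K2CO3 (3 equiv), n-Bu4NI (0.1 equiv), DMF, 60 °C
Reagents that add atoms: benzyl bromide, BrCc1ccccc1
Why: Williamson etherification under forcing conditions (excess base, iodide catalysis, heat) overcomes the chelation and flanking substituents of the 5-OH, and capping it removes an acidic ortho-phenol before the cross-coupling and the basic aldol step.

Step 6
Reactants: 9 5,7-bis(benzyloxy)-6-iodo-2-(4-methoxyphenyl)-4H-chromen-4-one; 10 (5-formyl-2-methoxyphenyl)boronic acid (2 equiv)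
Product: 11 3-[5,7-bis(benzyloxy)-2-(4-methoxyphenyl)-4-oxo-4H-chromen-6-yl]-4-methoxybenzaldehyde
Conditions: Pd(OAc)2 (5 mol %), SPhos (10 mol %), K3PO4 (3 equiv), toluene/H2O (10:1), degassed, 90 °C
Reagents that add atoms: none
Why: Suzuki–Miyaura coupling: the aryl iodide adds readily to zerovalent palladium and the bulky, electron-rich biarylphosphine SPhos promotes transmetalation and reductive elimination to the tri-ortho-substituted biaryl, while the aldehyde is inert to these conditions.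

Step 7
Reactants: 12 2',6'-dihydroxy-4'-methoxyacetophenone
Product: 13 1-[2-(benzyloxy)-6-hydroxy-4-methoxyphenyl]ethan-1-one
Conditions: BnBr (1.05 equiv), K2CO3 (1.1 equiv), acetone, reflux
Reagents that add atoms: benzyl bromide, BrCc1ccccc1
Why: Williamson mono-etherification: the two hydroxyls of 12 are equivalent, and once one is benzylated the other is held in a hydrogen bond to the ketone and reacts far more slowly, so one equivalent of BnBr gives the mono-ether.

Step 8
Reactants: 11 3-[5,7-bis(benzyloxy)-2-(4-methoxyphenyl)-4-oxo-4H-chromen-6-yl]-4-methoxybenzaldehyde; 13 1-[2-(benzyloxy)-6-hydroxy-4-methoxyphenyl]ethan-1-one (1.2 equiv)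
Product: 15 (E)-1-[2-(benzyloxy)-6-hydroxy-4-methoxyphenyl]-3-{3-[5,7-bis(benzyloxy)-2-(4-methoxyphenyl)-4-oxo-4H-chromen-6-yl]-4-methoxyphenyl}prop-2-en-1-one, via β-hydroxy ketone 14 (not isolated)
Conditions: KOH (50% aq., 10 equiv), EtOH/THF (2:1), 0 °C → rt, 24–48 h; then cold 1 M HCl
Reagents that add atoms: none
Why: Claisen–Schmidt (crossed aldol) condensation: 13 is the only enolisable partner and 11 the only aldehyde, the aldol adduct 14 dehydrates by E1cB to the conjugated (E)-enone (the thermodynamic geometry), and the fully O-protected flavone of 11 tolerates aqueous KOH at room temperature.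

Step 9
Reactants: 15 the (E)-chalcone from step 8 (any flavanone formed during work-up is carried along)
Product: 17 5,7-bis(benzyloxy)-6-{5-[5-(benzyloxy)-7-methoxy-4-oxo-4H-chromen-2-yl]-2-methoxyphenyl}-2-(4-methoxyphenyl)-4H-chromen-4-one, via flavanone 16 (not isolated)
Conditions: I2 (0.1–0.2 equiv), DMSO, 120 °C, 2–4 h; aq. Na2S2O3 quench
Reagents that add atoms: none
Why: Oxidative cyclisation of a 2'-hydroxychalcone: intramolecular oxa-Michael addition gives flavanone 16, which iodine dehydrogenates (α-iodination and loss of HI) while DMSO re-oxidises HI to I2, and the racemic C2 centre of 16 disappears on aromatisation of ring C.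

Step 10
Reactants: 17 the tri-O-benzyl biflavone from step 9
Product: 18 5,7-dihydroxy-6-[5-(5-hydroxy-7-methoxy-4-oxo-4H-chromen-2-yl)-2-methoxyphenyl]-2-(4-methoxyphenyl)-4H-chromen-4-one (CNP0281098.0)
Conditions: H2 (1 atm), Pd/C (10 wt % Pd), THF/MeOH (1:1), rt
Reagents that add atoms: none
Why: Catalytic hydrogenolysis cleaves only the three benzylic C–O bonds, since aryl methyl ethers are inert and the chromone C2=C3 bonds (aryl-conjugated vinylogous esters) are not reduced at 1 atm and room temperature if the reaction is stopped at full debenzylation.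

## Compound list

1 | 2',4',6'-trihydroxyacetophenone | CC(=O)c1c(O)cc(O)cc1O | starting material
2 | 4-methoxybenzoyl chloride | COc1ccc(C(=O)Cl)cc1 | starting material
3 | tetralithium enolate tris-phenoxide of 1 (not isolated) | [Li+].[Li+].[Li+].[Li+].C=C([O-])c1c([O-])cc([O-])cc1[O-] | intermediate
4 | 1-(4-methoxyphenyl)-3-(2,4,6-trihydroxyphenyl)propane-1,3-dione | COc1ccc(C(=O)CC(=O)c2c(O)cc(O)cc2O)cc1 | intermediate
5 | 2,5,7-trihydroxy-2-(4-methoxyphenyl)chroman-4-one, racemic hemiketal (not isolated) | COc1ccc(C2(O)CC(=O)c3c(O)cc(O)cc3O2)cc1 | intermediate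
6 | acacetin, 5,7-dihydroxy-2-(4-methoxyphenyl)-4H-chromen-4-one | COc1ccc(-c2cc(=O)c3c(O)cc(O)cc3o2)cc1 | intermediate
7 | 7-(benzyloxy)-5-hydroxy-2-(4-methoxyphenyl)-4H-chromen-4-one | COc1ccc(-c2cc(=O)c3c(O)cc(OCc4ccccc4)cc3o2)cc1 | intermediate
8 | 7-(benzyloxy)-5-hydroxy-6-iodo-2-(4-methoxyphenyl)-4H-chromen-4-one | COc1ccc(-c2cc(=O)c3c(O)c(I)c(OCc4ccccc4)cc3o2)cc1 | intermediate
9 | 5,7-bis(benzyloxy)-6-iodo-2-(4-methoxyphenyl)-4H-chromen-4-one | COc1ccc(-c2cc(=O)c3c(OCc4ccccc4)c(I)c(OCc4ccccc4)cc3o2)cc1 | intermediate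
10 | (5-formyl-2-methoxyphenyl)boronic acid | COc1ccc(C=O)cc1B(O)O | starting material
11 | 3-[5,7-bis(benzyloxy)-2-(4-methoxyphenyl)-4-oxo-4H-chromen-6-yl]-4-methoxybenzaldehyde | COc1ccc(-c2cc(=O)c3c(OCc4ccccc4)c(-c4cc(C=O)ccc4OC)c(OCc4ccccc4)cc3o2)cc1 | intermediate
12 | 2',6'-dihydroxy-4'-methoxyacetophenone | CC(=O)c1c(O)cc(OC)cc1O | starting material
13 | 1-[2-(benzyloxy)-6-hydroxy-4-methoxyphenyl]ethan-1-one | CC(=O)c1c(O)cc(OC)cc1OCc1ccccc1 | intermediate
14 | 1-[2-(benzyloxy)-6-hydroxy-4-methoxyphenyl]-3-{3-[5,7-bis(benzyloxy)-2-(4-methoxyphenyl)-4-oxo-4H-chromen-6-yl]-4-methoxyphenyl}-3-hydroxypropan-1-one, racemic aldol adduct (not isolated) | COc1ccc(-c2cc(=O)c3c(OCc4ccccc4)c(-c4cc(C(O)CC(=O)c5c(O)cc(OC)cc5OCc5ccccc5)ccc4OC)c(OCc4ccccc4)cc3o2)cc1 | intermediate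
15 | (E)-1-[2-(benzyloxy)-6-hydroxy-4-methoxyphenyl]-3-{3-[5,7-bis(benzyloxy)-2-(4-methoxyphenyl)-4-oxo-4H-chromen-6-yl]-4-methoxyphenyl}prop-2-en-1-one | COc1ccc(-c2cc(=O)c3c(OCc4ccccc4)c(-c4cc(/C=C/C(=O)c5c(O)cc(OC)cc5OCc5ccccc5)ccc4OC)c(OCc4ccccc4)cc3o2)cc1 | intermediate
16 | 5-(benzyloxy)-2-{3-[5,7-bis(benzyloxy)-2-(4-methoxyphenyl)-4-oxo-4H-chromen-6-yl]-4-methoxyphenyl}-7-methoxychroman-4-one, racemic flavanone (not isolated) | COc1ccc(-c2cc(=O)c3c(OCc4ccccc4)c(-c4cc(C5CC(=O)c6c(OCc7ccccc7)cc(OC)cc6O5)ccc4OC)c(OCc4ccccc4)cc3o2)cc1 | intermediate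
17 | 5,7-bis(benzyloxy)-6-{5-[5-(benzyloxy)-7-methoxy-4-oxo-4H-chromen-2-yl]-2-methoxyphenyl}-2-(4-methoxyphenyl)-4H-chromen-4-one | COc1ccc(-c2cc(=O)c3c(OCc4ccccc4)c(-c4cc(-c5cc(=O)c6c(OCc7ccccc7)cc(OC)cc6o5)ccc4OC)c(OCc4ccccc4)cc3o2)cc1 | intermediate
18 | 5,7-dihydroxy-6-[5-(5-hydroxy-7-methoxy-4-oxo-4H-chromen-2-yl)-2-methoxyphenyl]-2-(4-methoxyphenyl)-4H-chromen-4-one | COc1ccc(-c2cc(=O)c3c(O)c(-c4cc(-c5cc(=O)c6c(O)cc(OC)cc6o5)ccc4OC)c(O)cc3o2)cc1 | target

## Step count and risks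

Total steps: 10. Longest linear sequence: 9 steps (steps 1–6, then 8–10, from 1); step 7 is a one-step side branch.

**Step 4 (C6 versus C8 iodination).** The regiochemistry rests on substrate bias and must be confirmed on 8 (HMBC from the chelated 5-OH proton to the iodine-bearing, non-protonated C6). If C6/C8 mixtures form, the fallback sets out from 7 and comes back to the route at 11, replacing steps 4–6. Boronic acid 10 is converted by boron–lead exchange (Pb(OAc)4, cat. Hg(OAc)2, CHCl3, 40 °C) into (5-formyl-2-methoxyphenyl)lead triacetate F1. Pinhey arylation of phenol 7 with F1 (pyridine, CHCl3, 60 °C) runs by ligand coupling on the lead-bound phenoxide and can only reach C6, the single free position ortho to the 5-OH. It gives 3-[7-(benzyloxy)-5-hydroxy-2-(4-methoxyphenyl)-4-oxo-4H-chromen-6-yl]-4-methoxybenzaldehyde F2. Benzylation of the 5-OH of F2 (BnBr, K2CO3, n-Bu4NI, DMF, 60 °C) then gives 11.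

**Step 6 (Suzuki coupling to a tri-ortho-substituted biaryl).** Slow transmetalation at the doubly flanked iodide may let protodeboronation of 10 win. The fallback sets out from 9 and comes back at 11, replacing boron by zinc (Negishi coupling). Commercial 3-bromo-4-methoxybenzaldehyde is protected (ethylene glycol, cat. TsOH, toluene, Dean–Stark) as 2-(3-bromo-4-methoxyphenyl)-1,3-dioxolane F3. Bromine–lithium exchange (n-BuLi, THF, −78 °C) gives [5-(1,3-dioxolan-2-yl)-2-methoxyphenyl]lithium F4, and ZnCl2 converts it into [5-(1,3-dioxolan-2-yl)-2-methoxyphenyl]zinc chloride F5. Coupling of F5 with 9 (Pd(OAc)2, SPhos, THF, 60 °C) gives 5,7-bis(benzyloxy)-6-[5-(1,3-dioxolan-2-yl)-2-methoxyphenyl]-2-(4-methoxyphenyl)-4H-chromen-4-one F6. Acetal hydrolysis (1 M HCl, THF, rt) then gives 11.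

**Step 8 (aldol condensation in the presence of a flavone).** Hydroxide may open ring C of the flavone in 11, or the condensation may stall at the hindered, chelated acetophenone. The fallback sets out from 11 and comes back at 17, replacing steps 8 and 9 by an acyl-transfer route that avoids aqueous hydroxide. Pinnick oxidation of 11 (NaClO2, NaH2PO4, 2-methyl-2-butene, t-BuOH/THF/H2O, rt) gives 3-[5,7-bis(benzyloxy)-2-(4-methoxyphenyl)-4-oxo-4H-chromen-6-yl]-4-methoxybenzoic acid F7. Esterification with phenol 13 (EDC·HCl, DMAP, CH2Cl2, rt) gives 2-acetyl-3-(benzyloxy)-5-methoxyphenyl 3-[5,7-bis(benzyloxy)-2-(4-methoxyphenyl)-4-oxo-4H-chromen-6-yl]-4-methoxybenzoate F8. Baker–Venkataraman rearrangement (KOt-Bu, THF, 0 °C → rt) gives 1-[2-(benzyloxy)-6-hydroxy-4-methoxyphenyl]-3-{3-[5,7-bis(benzyloxy)-2-(4-methoxyphenyl)-4-oxo-4H-chromen-6-yl]-4-methoxyphenyl}propane-1,3-dione F9. Cyclodehydration (cat. TsOH, toluene, 90 °C) then gives 17.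

## Further compounds

F1 | step 4 | (5-formyl-2-methoxyphenyl)lead triacetate | COc1ccc(C=O)cc1[Pb](OC(C)=O)(OC(C)=O)OC(C)=O
F2 | step 4 | 3-[7-(benzyloxy)-5-hydroxy-2-(4-methoxyphenyl)-4-oxo-4H-chromen-6-yl]-4-methoxybenzaldehyde | COc1ccc(-c2cc(=O)c3c(O)c(-c4cc(C=O)ccc4OC)c(OCc4ccccc4)cc3o2)cc1
F3 | step 6 | 2-(3-bromo-4-methoxyphenyl)-1,3-dioxolane | COc1ccc(C2OCCO2)cc1Br
F4 | step 6 | [5-(1,3-dioxolan-2-yl)-2-methoxyphenyl]lithium | [Li]c1cc(C2OCCO2)ccc1OC
F5 | step 6 | [5-(1,3-dioxolan-2-yl)-2-methoxyphenyl]zinc chloride | Cl[Zn]c1cc(C2OCCO2)ccc1OC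
F6 | step 6 | 5,7-bis(benzyloxy)-6-[5-(1,3-dioxolan-2-yl)-2-methoxyphenyl]-2-(4-methoxyphenyl)-4H-chromen-4-one | COc1ccc(-c2cc(=O)c3c(OCc4ccccc4)c(-c4cc(C5OCCO5)ccc4OC)c(OCc4ccccc4)cc3o2)cc1
F7 | step 8 | 3-[5,7-bis(benzyloxy)-2-(4-methoxyphenyl)-4-oxo-4H-chromen-6-yl]-4-methoxybenzoic acid | COc1ccc(-c2cc(=O)c3c(OCc4ccccc4)c(-c4cc(C(=O)O)ccc4OC)c(OCc4ccccc4)cc3o2)cc1
F8 | step 8 | 2-acetyl-3-(benzyloxy)-5-methoxyphenyl 3-[5,7-bis(benzyloxy)-2-(4-methoxyphenyl)-4-oxo-4H-chromen-6-yl]-4-methoxybenzoate | COc1ccc(-c2cc(=O)c3c(OCc4ccccc4)c(-c4cc(C(=O)Oc5cc(OC)cc(OCc6ccccc6)c5C(C)=O)ccc4OC)c(OCc4ccccc4)cc3o2)cc1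
F9 | step 8 | 1-[2-(benzyloxy)-6-hydroxy-4-methoxyphenyl]-3-{3-[5,7-bis(benzyloxy)-2-(4-methoxyphenyl)-4-oxo-4H-chromen-6-yl]-4-methoxyphenyl}propane-1,3-dione | COc1ccc(-c2cc(=O)c3c(OCc4ccccc4)c(-c4cc(C(=O)CC(=O)c5c(O)cc(OC)cc5OCc5ccccc5)ccc4OC)c(OCc4ccccc4)cc3o2)cc1
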